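# Design of a synthesis of 5-hydroxy-2-(4-hydroxyphenoxy)-7-[(3-methylbut-2-en-1-yl)oxy]-4H-chromen-4-one (16) by chromium-mediated construction of the hydroquinone ring

## The problem

Compound 16 is a 2-aryloxychromone: a benzopyran-4-one (benzo ring A, pyranone ring C) whose C2 carries, through an enol-ether oxygen, a para-hydroxyphenyl ring B. It has no stereocentre and no stereogenic double bond, so the task is connectivity and the fate of four oxygens: O5 free and hydrogen-bonded to C4=O, O7 as the 3-methylbut-2-enyl (prenyl) ether, O4' free, and O–C1' as the bridge to C2. Two groups limit the reagents that may be used late. The prenyl ether ionises under strong protic or Lewis acid (the allyl cation then migrates to the electron-rich ring A), is epoxidised by peracids and is lost on hydrogenolysis. The C2–O–aryl unit is a vinylogous carbonate: alkoxides, hydroxide and amines add at C2 and expel the phenoxide, and hot acid can do the same through the 4-hydroxybenzopyrylium ion. The end game must therefore be short, free of strong nucleophiles and limited to dilute acid. The feature that opens a less obvious route is ring B itself: it carries only the ether oxygen at C1' and the hydroxyl at C4', para to each other, with C2', C3', C5' and C6' unsubstituted. That is exactly the 4-alkoxyphenol formed when a vinyl(oxy)carbene ligand (C1', C2', C3'), a two-carbon alkyne (C5', C6') and one carbonyl ligand (C4' with its oxygen) are joined on chromium.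

## Retrosynthesis

**16 from 15.** The last bond cut is O5–CH2 of a methoxymethyl ether. The 5-hydroxyl has to be masked while chromium is present, because a free phenol could exchange at the strongly electrophilic carbene carbon of 12. An acetal is chosen because it withstands strong base, peroxide and organometallic reagents and is most easily cleaved when it sits peri to C4=O. The forward step asks only that dilute acid spares the prenyl ether and the C2 aryloxy link.

**15 from 12 and 13.** Ring B is taken apart at C1'–C6', C5'–C4' and C4'–C3'. This leaves the vinylcarbene ligand of 12, ethyne 13 and a carbonyl ligand already bound to the metal; the arene appears first as its η6-Cr(CO)3 complex 14, from which air removes the metal. The neighbouring cuts, O–C1' or C2–O, are ordinary ether formations from a monoprotected hydroquinone and are kept in reserve. The benzannulation instead fixes the para relationship of the two oxygens by mechanism and needs no differentiation of hydroquinone oxygens. The precursor is simpler by a whole ring. The forward reaction must be faster than the decay of a labile carbene complex and must leave the prenyl alkene and the acetal alone.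

**12 from 11 and 7.** The bond between the carbene oxygen and chromone C2 is cut, giving the acylmetalate 11 as oxygen nucleophile and the 2-sulfonylchromone 7 as electrophile. The reverse polarity (a chromone 2-oxide attacking an activated carbene carbon) is rejected because that anion is ambident and reacts mainly at O4, giving the coumarin isomer. In 7 the 4-oxo pattern is already fixed. The forward step must run between −40 and −20 °C, where 12 survives.

**11 from 8 and 9.** The bond between the vinyl carbon and the former carbonyl carbon is cut. Addition of vinylmagnesium bromide 9 to Cr(CO)6 8 gives the magnesium acylate 10, and cation exchange gives the tetramethylammonium salt 11, a form that can be weighed and dissolved in dichloromethane.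

**7 from 6, 5 and 4.** Sulfone 7 comes from sulfide 6 by oxidation at sulfur, and 6 from thione 5 by S-methylation. Ring C of 5 is cut at O1–C2 and C2–C3, which leaves the 2-hydroxyacetophenone 4 and a one-carbon thiocarbonyl electrophile. This standard annulation puts a sulfur leaving group on C2 and nothing on C3. The only demand beyond routine is that the sulfur be oxidised without touching the trisubstituted alkene.

**4 from 3, and 3 from 1 and 2.** The acetal and the prenyl ether are removed in turn. Phloroacetophenone 1 is symmetric: its 4-hydroxyl is the only one not chelated to the ketone and the most acidic, so prenyl bromide 2 goes there first. The two ortho hydroxyls of 3 are equivalent, and once one is etherified the other is locked in the hydrogen bond, so mono-protection to 4 is self-limiting.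

## Roads not taken

**Alternative 1: olefination of a carbonate carbonyl.** The cut is C2=C3 of ring C. In the forward sense the acyl ylide A2, which carries a mixed diaryl carbonate on the neighbouring phenol oxygen, is heated; the ylide carbon adds to the carbonate carbonyl and loss of the phosphine oxide closes the pyranone to give A1, one desilylation away from 16.
- Merits: ring B is bought with both oxygens in place, no metal or gas is needed, the 5-hydroxyl is already free in A1, and intramolecular olefination of ester carbonyls by stabilised acyl ylides is an established way to 2-substituted chromones.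
- Weak points: the carbonyl is a diaryl carbonate with two aryloxide leaving groups. The betaine can expel an aryloxide and end as a C-acylated ylide instead of collapsing to the alkene, and a carbonate is a poorer acceptor than an ester. A2 also requires α-functionalisation of a very electron-rich acetophenone, where ring halogenation competes, and a mixed carbonate on one of two ortho hydroxyls.
- Comparison: in closeness of precedent this road is better than the chosen one, and it is about as long. The chosen plan sets against it that ring B is made, so no unsymmetrical carbonate and no monoprotected hydroquinone have to be managed; that every step before the chromium chemistry is routine; and that sulfone 7 is one known substitution away from 15 if the key step fails. The key step of the chosen plan is the less certain of the two.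

**Alternative 2: photochemical benzannulation of ring A.** The cuts are C4a–C5, C5–C6 and C7–C8. Irradiation of the pyranonyl diazo ketone A4 with the silyl ynol ether A5 would give, through Wolff rearrangement, [2+2] addition, four-electron ring opening and six-electron closure onto the pyranone double bond, the chromone A3 with O5 free and O7 silylated.
- Merits: the 5,7-pattern of ring A and the differentiation of O5 from O7 follow from mechanism, and the step is convergent.
- Weak points: A4 needs a 2-aryloxy-4-pyranone bearing a carboxyl-derived side chain, which is no easier than ring C of the target. The 4-pyranone chromophore is itself photoactive. The electrocyclisation must engage a double bond of a cross-conjugated, partly aromatic ring. After the key step the more robust silyl ether on O7 must be removed beside the less robust one on O4', followed by prenylation and a second desilylation.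
- Comparison: both plans rest on a benzannulation without direct precedent. This one builds the ring with the harder substitution pattern, which is a real merit. The chosen plan gets that pattern from symmetric 1 in two routine steps and needs a single deprotection after its key step, so it is shorter where it matters.

**Alternative 3: carbonylative three-component assembly.** The cuts are C4–C4a, C3–C4 and O1–C2. The iodophenol A7 and the aryl ynol ether A8 would be joined under palladium-catalysed carbonylation to an aryl ynone, and 6-endo attack of the phenoxide would close ring C to give A6.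
- Merits: it is the most convergent road, with three simple pieces and one catalytic step, and carbonylative annulation of 2-iodophenols with terminal alkynes is established chromone chemistry.
- Weak points: A8 is prone to hydration and to amine addition under the basic conditions, and 5-exo closure competes. Decisively, A6 carries three methyl ethers. Cleaving them calls for strong Lewis acids or nucleophiles that threaten the C2 aryloxy link, and the resulting triol must then be prenylated at O7 alone.
- Comparison: up to the skeleton this road is shorter and better precedented than the chosen plan. The gap between A6 and 16 is the hard part. The chosen plan spends its steps early, carries the prenyl ether from step 1 and ends with one mild deprotection.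

Key step: step 8

Assumption: the target has no stereocentre, so no configuration is set anywhere; in SMILES the η6-bound Cr(CO)3 fragment of 14 is written beside the arene, joined by a dot.

## Route

Step 1
Reactants: 1 2,4,6-trihydroxyacetophenone; 2 prenyl bromide (1-bromo-3-methylbut-2-ene)
Product: 3 1-{2,6-dihydroxy-4-[(3-methylbut-2-en-1-yl)oxy]phenyl}ethan-1-one
Conditions: K2CO3 (1.0 equiv), acetone, rt to 50 °C
Reagents that add atoms: none
Why: Williamson etherification; the 4-hydroxyl is the only one not chelated to the ketone and the most acidic, so one equivalent of weak base in acetone alkylates it on oxygen in preference to the two hydrogen-bonded ortho hydroxyls.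

Step 2
Reactants: 3 1-{2,6-dihydroxy-4-[(3-methylbut-2-en-1-yl)oxy]phenyl}ethan-1-one
Product: 4 1-{2-hydroxy-6-(methoxymethoxy)-4-[(3-methylbut-2-en-1-yl)oxy]phenyl}ethan-1-one
Conditions: MOMCl (1.1 equiv), i-Pr2NEt, CH2Cl2, 0 °C to rt
Reagents that add atoms: chloromethyl methyl ether, COCCl
Why: Acetal protection of a phenol; the two ortho hydroxyls are equivalent, and after the first is etherified the second is held in the hydrogen bond to the ketone, so the reaction should stop at the mono-ether, as is usual for 2,6-dihydroxyacetophenones.

Step 3
Reactants: 4 1-{2-hydroxy-6-(methoxymethoxy)-4-[(3-methylbut-2-en-1-yl)oxy]phenyl}ethan-1-one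
Product: 5 4-hydroxy-5-(methoxymethoxy)-7-[(3-methylbut-2-en-1-yl)oxy]-2H-chromene-2-thione
Conditions: CS2 (1.5 equiv), KOtBu (3 equiv), THF, 0 °C to rt; cold 1 M aq. AcOH work-up
Reagents that add atoms: carbon disulfide, S=C=S
Why: Claisen-type thioacylation of the ketone enolate followed by closure of the phenol oxygen on the dithiocarboxyl carbon with loss of hydrogen sulfide, the standard route from 2-hydroxyacetophenones to 4-hydroxychromene-2-thiones; acetal and allyl ether are inert to KOtBu and to cold dilute acetic acid.

Step 4
Reactants: 5 4-hydroxy-5-(methoxymethoxy)-7-[(3-methylbut-2-en-1-yl)oxy]-2H-chromene-2-thione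
Product: 6 5-(methoxymethoxy)-7-[(3-methylbut-2-en-1-yl)oxy]-2-(methylsulfanyl)-4H-chromen-4-one
Conditions: MeI (1.1 equiv), K2CO3, acetone, rt
Reagents that add atoms: iodomethane, CI
Why: S-Alkylation of the ambident thione anion at its soft sulfur, which locks the 4-oxo (chromone) tautomer; routine for this heterocycle.

Step 5
Reactants: 6 5-(methoxymethoxy)-7-[(3-methylbut-2-en-1-yl)oxy]-2-(methylsulfanyl)-4H-chromen-4-one
Product: 7 2-(methanesulfonyl)-5-(methoxymethoxy)-7-[(3-methylbut-2-en-1-yl)oxy]-4H-chromen-4-one
Conditions: (NH4)6Mo7O24·4H2O (10 mol%), 30% aq. H2O2 (5 equiv), EtOH/THF, 0 °C to rt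
Reagents that add atoms: hydrogen peroxide, OO
Why: Peroxomolybdate-catalysed oxidation of sulfide to sulfone, the usual choice for electron-poor heteroaryl sulfides that carry isolated alkenes (as in the preparation of Julia–Kocienski sulfones); the metal peroxo species oxidises sulfur far faster than an unactivated trisubstituted alkene, which a peracid would not spare.

Step 6
Reactants: 8 chromium hexacarbonyl Cr(CO)6; 9 vinylmagnesium bromide CH2=CHMgBr
Product: 11 tetramethylammonium pentacarbonyl(1-oxidoprop-2-en-1-ylidene)chromate [Me4N][(OC)5Cr=C(O)CH=CH2], via bromomagnesium acylate 10 (not isolated)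
Conditions: THF, 0 °C to rt; then Me4NBr, degassed H2O, 0 °C; dried and stored cold under argon
Reagents that add atoms: tetramethylammonium bromide, C[N+](C)(C)C.[Br-]
Why: Classical acylmetalate synthesis: the organomagnesium adds to a carbonyl ligand of zerovalent chromium, and cation metathesis gives the tetramethylammonium salt, the form in which such acylates are handled and O-functionalised.

Step 7
Reactants: 7 2-(methanesulfonyl)-5-(methoxymethoxy)-7-[(3-methylbut-2-en-1-yl)oxy]-4H-chromen-4-one; 11 tetramethylammonium pentacarbonyl(1-oxidoprop-2-en-1-ylidene)chromate [Me4N][(OC)5Cr=C(O)CH=CH2]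
Product: 12 pentacarbonyl[1-({5-(methoxymethoxy)-7-[(3-methylbut-2-en-1-yl)oxy]-4-oxo-4H-chromen-2-yl}oxy)prop-2-en-1-ylidene]chromium
Conditions: 11 (1.2 equiv), CH2Cl2, −40 to −20 °C, argon, dark; the cold solution is used at once
Reagents that add atoms: none
Why: Proposed new method: the acylate oxygen adds to C2 of 7, which is both the β-carbon of the chromone enone and the carbon bearing the sulfonyl group, and the resulting enolate expels methanesulfinate to leave the carbene oxygen on C2; the closest known reactions are the O-acylation of tetramethylammonium acylmetalates by acyl halides to acyloxycarbene complexes at −40 °C and the displacement of 2-sulfonylchromones by phenoxides, and the product, a vinylogous acyloxycarbene complex, is kept cold for the same reason that acyloxycarbene complexes are.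

Step 8
Reactants: 12 pentacarbonyl[1-({5-(methoxymethoxy)-7-[(3-methylbut-2-en-1-yl)oxy]-4-oxo-4H-chromen-2-yl}oxy)prop-2-en-1-ylidene]chromium; 13 ethyne
Product: 15 2-(4-hydroxyphenoxy)-5-(methoxymethoxy)-7-[(3-methylbut-2-en-1-yl)oxy]-4H-chromen-4-one, via arene tricarbonylchromium complex 14 (not isolated)
Conditions: ethyne (1 atm, acetone-free), THF/CH2Cl2, −40 to 40 °C; then air, MeCN, daylight, rt
Reagents that add atoms: none
Why: Proposed new method: a Dötz [3+2+1] benzannulation, whose closest known form is the reaction of alkenyl(alkoxy)carbene Cr(CO)5 complexes with alkynes to give 4-alkoxyphenol Cr(CO)3 complexes, here carried out on a carbene whose oxygen is of the vinylogous acyloxy type and with ethyne itself. Loss of a cis carbonyl ligand, made easier by the weakly donating carbene oxygen, lets ethyne coordinate and insert into the Cr=C1' bond (C1'–C6'), and carbonyl insertion then gives the chromium-bound vinylketene (C5'–C4'). Ring B closes by a thermal six-electron disrotatory electrocyclisation of this dienylketene, which joins C4' to the vinyl terminus C3'; tautomerisation of the cyclohexadienone gives the phenol as its η6-Cr(CO)3 complex 14. No stereocentre is formed. The step needs benzannulation to prevail over cyclobutenone, furan and two-alkyne products, which an alkenyl (not aryl) carbene, THF as donor solvent and a low standing concentration of ethyne should secure; ethyne is symmetric, so there is no regiochemical question, and the ether oxygen ends para to the new hydroxyl by mechanism. The prenyl alkene and the chromone C2=C3 bond are far poorer partners for the carbene than a terminal alkyne, and the acetal keeps the 5-hydroxyl from exchanging at the carbene carbon. Air and light are used instead of a ceric oxidant to free the arene, so that the hydroquinone monoether is not taken on to the quinone.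

Step 9
Reactants: 15 2-(4-hydroxyphenoxy)-5-(methoxymethoxy)-7-[(3-methylbut-2-en-1-yl)oxy]-4H-chromen-4-one
Product: 16 5-hydroxy-2-(4-hydroxyphenoxy)-7-[(3-methylbut-2-en-1-yl)oxy]-4H-chromen-4-one
Conditions: 1 M aq. HCl, MeOH/THF, rt
Reagents that add atoms: none
Why: Acid-catalysed acetal cleavage; the ether peri to C4=O is the most labile group in the molecule because the freed hydroxyl is stabilised by the hydrogen bond to the carbonyl, so dilute acid at room temperature should remove it while the prenyl ether and the C2 aryloxy link persist.

## Compound list

1 | 2,4,6-trihydroxyacetophenone | CC(=O)c1c(O)cc(O)cc1O | starting material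
2 | prenyl bromide (1-bromo-3-methylbut-2-ene) | CC(C)=CCBr | starting material
3 | 1-{2,6-dihydroxy-4-[(3-methylbut-2-en-1-yl)oxy]phenyl}ethan-1-one | CC(=O)c1c(O)cc(OCC=C(C)C)cc1O | intermediate
4 | 1-{2-hydroxy-6-(methoxymethoxy)-4-[(3-methylbut-2-en-1-yl)oxy]phenyl}ethan-1-one | CC(=O)c1c(O)cc(OCC=C(C)C)cc1OCOC | intermediate
5 | 4-hydroxy-5-(methoxymethoxy)-7-[(3-methylbut-2-en-1-yl)oxy]-2H-chromene-2-thione | OC1=CC(=S)Oc2cc(OCC=C(C)C)cc(OCOC)c12 | intermediate
6 | 5-(methoxymethoxy)-7-[(3-methylbut-2-en-1-yl)oxy]-2-(methylsulfanyl)-4H-chromen-4-one | CSc1cc(=O)c2c(OCOC)cc(OCC=C(C)C)cc2o1 | intermediate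
7 | 2-(methanesulfonyl)-5-(methoxymethoxy)-7-[(3-methylbut-2-en-1-yl)oxy]-4H-chromen-4-one | CS(=O)(=O)c1cc(=O)c2c(OCOC)cc(OCC=C(C)C)cc2o1 | intermediate
8 | chromium hexacarbonyl Cr(CO)6 | O=C=[Cr](=C=O)(=C=O)(=C=O)(=C=O)=C=O | starting material
9 | vinylmagnesium bromide CH2=CHMgBr | C=C[Mg]Br | starting material
10 | bromomagnesium pentacarbonyl(1-oxidoprop-2-en-1-ylidene)chromate (OC)5Cr=C(OMgBr)CH=CH2 (not isolated) | C=CC(O[Mg]Br)=[Cr](=C=O)(=C=O)(=C=O)(=C=O)=C=O | intermediate
11 | tetramethylammonium pentacarbonyl(1-oxidoprop-2-en-1-ylidene)chromate [Me4N][(OC)5Cr=C(O)CH=CH2] | C=CC([O-])=[Cr](=C=O)(=C=O)(=C=O)(=C=O)=C=O.C[N+](C)(C)C | intermediate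
12 | pentacarbonyl[1-({5-(methoxymethoxy)-7-[(3-methylbut-2-en-1-yl)oxy]-4-oxo-4H-chromen-2-yl}oxy)prop-2-en-1-ylidene]chromium | C=CC(Oc1cc(=O)c2c(OCOC)cc(OCC=C(C)C)cc2o1)=[Cr](=C=O)(=C=O)(=C=O)(=C=O)=C=O | intermediate
13 | ethyne | C#C | starting material
14 | tricarbonyl{η6-2-(4-hydroxyphenoxy)-5-(methoxymethoxy)-7-[(3-methylbut-2-en-1-yl)oxy]-4H-chromen-4-one}chromium, Cr(CO)3 on the hydroquinone ring (not isolated) | CC(C)=CCOc1cc(OCOC)c2c(=O)cc(Oc3ccc(O)cc3)oc2c1.O=C=[Cr](=C=O)=C=O | intermediate
15 | 2-(4-hydroxyphenoxy)-5-(methoxymethoxy)-7-[(3-methylbut-2-en-1-yl)oxy]-4H-chromen-4-one | CC(C)=CCOc1cc(OCOC)c2c(=O)cc(Oc3ccc(O)cc3)oc2c1 | intermediate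
16 | 5-hydroxy-2-(4-hydroxyphenoxy)-7-[(3-methylbut-2-en-1-yl)oxy]-4H-chromen-4-one | CC(C)=CCOc1cc(O)c2c(=O)cc(Oc3ccc(O)cc3)oc2c1 | target

## Step count and risk

Total steps: 9. Longest linear sequence: 8 (steps 1 to 5, then 7, 8 and 9); step 6 is a one-step side branch that supplies 11.

Least certain steps:

**Step 8 (key step, proposed new method).** The carbene complex may decay thermally before it loses a carbonyl ligand and takes up the alkyne. Ethyne may insert repeatedly and give oligomers or two-alkyne products, and the vinylketene may be diverted to a cyclobutenone; all three are more likely because ethyne is a slow partner and the carbene is unusually electrophilic. The fallback sets out from 7 and comes back at 15, using known chemistry only. Sulfone 7 is stirred with 4-(tert-butyldimethylsilyloxy)phenol (CC(C)(C)[Si](C)(C)Oc1ccc(O)cc1) and K2CO3 in acetone at room temperature, where phenoxide addition–elimination at C2 gives 2-[4-(tert-butyldimethylsilyloxy)phenoxy]-5-(methoxymethoxy)-7-[(3-methylbut-2-en-1-yl)oxy]-4H-chromen-4-one F1. Bu4NF buffered with AcOH in THF at 0 °C then frees the phenol to give 15.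

**Step 7 (proposed new method).** Substitution at C2 may be too slow at the temperatures the product tolerates. The liberated sulfinate may add in conjugate fashion to the vinyl group of the carbene complex, and the acylate may react through carbon instead of oxygen. The fallback sets out from 7 and comes back at 15 by known reactions that still install the para oxygen last. Sulfone 7 and 4-(4,4,5,5-tetramethyl-1,3,2-dioxaborolan-2-yl)phenol (CC1(C)OB(c2ccc(O)cc2)OC1(C)C) with K2CO3 in DMF give 5-(methoxymethoxy)-7-[(3-methylbut-2-en-1-yl)oxy]-2-[4-(4,4,5,5-tetramethyl-1,3,2-dioxaborolan-2-yl)phenoxy]-4H-chromen-4-one F2. Oxidation of the carbon–boron bond with NaBO3·4H2O in THF/H2O at room temperature gives 15.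

**Step 5.** Over-oxidation may reach the prenyl alkene (epoxidation) before the second oxygen is delivered to the deactivated sulfur, or the sulfone may be solvolysed at C2 once formed. The fallback sets out from 6 and comes back at 12. One equivalent of mCPBA in CH2Cl2 at −40 °C, where sulfur oxidation far outruns epoxidation, gives 2-(methanesulfinyl)-5-(methoxymethoxy)-7-[(3-methylbut-2-en-1-yl)oxy]-4H-chromen-4-one F3 (racemic at sulfur). The sulfinyl group then serves as the leaving group towards 11 under the conditions of step 7, to give 12.

**Step 9.** Protonation of the trisubstituted alkene and ionisation of the allyl ether may accompany acetal cleavage, with loss of the prenyl group or its transfer to ring A. In the fallback the loss is accepted; it sets out from 15 and comes back at 16. CF3CO2H with Et3SiH as cation trap in CH2Cl2 at 0 °C strips both the acetal and the prenyl ether to give 5,7-dihydroxy-2-(4-hydroxyphenoxy)-4H-chromen-4-one F4. The prenyl group is then put back at O7 alone with 2 and one equivalent of KHCO3 in DMF: the 7-hydroxyl, a vinylogous acid para to C4=O, is the most acidic of the three, and the 5-hydroxyl is chelated.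

**Step 1.** Alkylation may spread to carbon (C3 of the phloroglucinol ring) and to a second oxygen, since the phenoxide of 1 is an ambident, highly activated nucleophile. The fallback sets out from 1 and comes back at 3 and makes no new compound (F0). A Mitsunobu etherification with 3-methylbut-2-en-1-ol (CC(C)=CCO), PPh3 and diisopropyl azodicarboxylate in THF at 0 °C activates the alcohol and not the phenol, so that only the most acidic, unchelated 4-hydroxyl is alkylated and it reacts on oxygen.

## Further compounds

F1 | step 8 | 2-[4-(tert-butyldimethylsilyloxy)phenoxy]-5-(methoxymethoxy)-7-[(3-methylbut-2-en-1-yl)oxy]-4H-chromen-4-one | CC(C)=CCOc1cc(OCOC)c2c(=O)cc(Oc3ccc(O[Si](C)(C)C(C)(C)C)cc3)oc2c1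
F2 | step 7 | 5-(methoxymethoxy)-7-[(3-methylbut-2-en-1-yl)oxy]-2-[4-(4,4,5,5-tetramethyl-1,3,2-dioxaborolan-2-yl)phenoxy]-4H-chromen-4-one | CC(C)=CCOc1cc(OCOC)c2c(=O)cc(Oc3ccc(B4OC(C)(C)C(C)(C)O4)cc3)oc2c1
F3 | step 5 | 2-(methanesulfinyl)-5-(methoxymethoxy)-7-[(3-methylbut-2-en-1-yl)oxy]-4H-chromen-4-one (racemic at sulfur) | CS(=O)c1cc(=O)c2c(OCOC)cc(OCC=C(C)C)cc2o1
F4 | step 9 | 5,7-dihydroxy-2-(4-hydroxyphenoxy)-4H-chromen-4-one | O=c1cc(Oc2ccc(O)cc2)oc2cc(O)cc(O)c12
F0 | step 1 | none | none
A1 | alternative 1 | 2-[4-(tert-butyldimethylsilyloxy)phenoxy]-5-hydroxy-7-[(3-methylbut-2-en-1-yl)oxy]-4H-chromen-4-one | CC(C)=CCOc1cc(O)c2c(=O)cc(Oc3ccc(O[Si](C)(C)C(C)(C)C)cc3)oc2c1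
A2 | alternative 1 | 4-(tert-butyldimethylsilyloxy)phenyl 3-hydroxy-5-[(3-methylbut-2-en-1-yl)oxy]-2-[(triphenyl-λ5-phosphanylidene)acetyl]phenyl carbonate | CC(C)=CCOc1cc(O)c(C(=O)C=P(c2ccccc2)(c2ccccc2)c2ccccc2)c(OC(=O)Oc2ccc(O[Si](C)(C)C(C)(C)C)cc2)c1
A3 | alternative 2 | 5-hydroxy-7-(triisopropylsilyloxy)-2-[4-(tert-butyldimethylsilyloxy)phenoxy]-4H-chromen-4-one | CC(C)[Si](Oc1cc(O)c2c(=O)cc(Oc3ccc(O[Si](C)(C)C(C)(C)C)cc3)oc2c1)(C(C)C)C(C)C
A4 | alternative 2 | 2-[4-(tert-butyldimethylsilyloxy)phenoxy]-6-(diazoacetyl)-4H-pyran-4-one | [N-]=[N+]=CC(=O)c1cc(=O)cc(Oc2ccc(O[Si](C)(C)C(C)(C)C)cc2)o1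
A5 | alternative 2 | (triisopropylsilyloxy)ethyne | C#CO[Si](C(C)C)(C(C)C)C(C)C
A6 | alternative 3 | 5,7-dimethoxy-2-(4-methoxyphenoxy)-4H-chromen-4-one | COc1ccc(Oc2cc(=O)c3c(OC)cc(OC)cc3o2)cc1
A7 | alternative 3 | 2-iodo-3,5-dimethoxyphenol | COc1cc(O)c(I)c(OC)c1
A8 | alternative 3 | 1-(ethynyloxy)-4-methoxybenzene | C#COc1ccc(OC)cc1
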